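The two ring C pyranones are disconnected at C4–C4a and C4'–C4a', which leads back to a C2-symmetric hexamethoxybiphenyl-2,2'-diol carrying a 4-methoxyphenylacetyl group on each O8a. A twofold Lewis-acid Fries shift moves both acyl groups from O8a to C4a in one operation and forms the two aryl–carbonyl bonds without closing a ring. It exploits ring A, in which C4a is the only unsubstituted carbon: it lies ortho to O8a, while C5, C6 and C7 bear oxygen and C8 holds the biaryl axis. An Ullmann coupling supplies the biaryl; formamide acetal closure onto O8a and global demethylation complete the target.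

Key step: step 4

Assumption: the target SMILES defines no axial configuration, so the hindered C8–C8' axis is carried as the racemate; atoms are named by chromone numbering (C8 = biphenyl C1, C8a = C2, C4a = C3, C5 = C4, C6 = C5, C7 = C6).

Step 1
Reactants: 1 2-bromo-3,4,5-trimethoxybenzaldehyde (two molecules)
Product: 2 4,4',5,5',6,6'-hexamethoxybiphenyl-2,2'-dicarbaldehyde
Conditions: Cu powder (activated, 4 equiv), DMF, 150 °C, argon
Reagents that add atoms: none
Why: Ullmann reductive homocoupling: the ortho-formyl group activates the C–Br bond toward copper, and the arylcopper formed couples with a second molecule of 1, a reaction type that tolerates the four ortho substituents and gives the C8–C8' axis as the racemate.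

Step 2
Reactants: 2 4,4',5,5',6,6'-hexamethoxybiphenyl-2,2'-dicarbaldehyde
Product: 4 4,4',5,5',6,6'-hexamethoxybiphenyl-2,2'-diol, via diformate 3 (not isolated)
Conditions: mCPBA (3 equiv), CH2Cl2, 0 °C → rt; aq. Na2S2O3/NaHCO3 wash; then K2CO3 (cat.), MeOH, rt, argon
Reagents that add atoms: 3-chloroperoxybenzoic acid (mCPBA), O=C(OO)c1cccc(Cl)c1
Why: Baeyer–Villiger (Dakin-type) oxidation: in the peracid adduct the electron-rich aryl group, which has a methoxy group para to the formyl carbon, migrates to oxygen in preference to hydrogen, and mild methanolysis of the aryl formate frees O8a, while the non-basic oxidation avoids an intramolecular Cannizzaro reaction between the two neighbouring aldehydes.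

Step 3
Reactants: 4 4,4',5,5',6,6'-hexamethoxybiphenyl-2,2'-diol; 5 4-methoxyphenylacetic acid (2.4 equiv)
Product: 6 4,4',5,5',6,6'-hexamethoxybiphenyl-2,2'-diyl bis[(4-methoxyphenyl)acetate]
Conditions: DCC (2.4 equiv), DMAP (0.2 equiv), CH2Cl2, 0 °C → rt
Reagents that add atoms: 4-methoxyphenylacetic acid (5), COc1ccc(CC(=O)O)cc1
Why: Steglich esterification: DMAP carries the acyl group from the O-acylisourea to the two phenols, which are hindered by the axis but are the only nucleophiles present, so the symmetric bis-ester should form cleanly.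

Step 4
Reactants: 6 4,4',5,5',6,6'-hexamethoxybiphenyl-2,2'-diyl bis[(4-methoxyphenyl)acetate]
Product: 7 1,1'-(2,2'-dihydroxy-4,4',5,5',6,6'-hexamethoxybiphenyl-3,3'-diyl)bis[2-(4-methoxyphenyl)ethanone]
Conditions: TiCl4 (6 equiv), CH2Cl2, −10 °C → rt; then cold 1 M HCl
Reagents that add atoms: none
Why: TiCl4 binds the ester carbonyl and ionises the O8a–acyl bond to a closely held aryloxytitanium/acyl electrophile pair, the acyl group attacks C4a in a Friedel–Crafts sense, and the ortho-hydroxy ketone stays bound to titanium through O8a and the new carbonyl until aqueous acid releases it. The closest known reaction type is the Lewis-acid Fries rearrangement of aryl arylacetates to 2-hydroxydeoxybenzoins, here run twice on one C2-symmetric substrate. No ring is closed and no stereocentre is formed, and the racemic C8–C8' axis from step 1 is untouched. The step needs site selectivity, and the substitution pattern supplies it: C4a is the only CH of each biphenyl ring, it is activated by O8a and O5 (ortho) and O7 (para), and the para position C6 is blocked, so even an acyl group that passes between molecules can only land on a C4a. It also needs chemoselectivity over loss of CO from the arylacetyl electrophile and over cleavage of the O5 methyl ether; a temperature at or below room temperature and the binding of titanium between O8a and the carbonyl should secure both, so that O8a emerges free and O5 stays methylated for the ring closure.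

Step 5
Reactants: 7 1,1'-(2,2'-dihydroxy-4,4',5,5',6,6'-hexamethoxybiphenyl-3,3'-diyl)bis[2-(4-methoxyphenyl)ethanone]; 8 N,N-dimethylformamide dimethyl acetal (6 equiv)
Product: 10 5,5',6,6',7,7'-hexamethoxy-3,3'-bis(4-methoxyphenyl)-4H,4'H-[8,8'-bichromene]-4,4'-dione, via bis(enaminone) 9 (not isolated)
Conditions: toluene, 100 °C
Reagents that add atoms: N,N-dimethylformamide dimethyl acetal (8), COC(OC)N(C)C
Why: Isoflavone synthesis from a 2-hydroxydeoxybenzoin with a formamide acetal: the acidic benzylic CH2 condenses with 8 to the enaminone, and O8a, the only free hydroxyl next to the ketone because O5 is methylated, adds to the enamine carbon with loss of dimethylamine (addition–elimination) to close ring C.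

Step 6
Reactants: 10 5,5',6,6',7,7'-hexamethoxy-3,3'-bis(4-methoxyphenyl)-4H,4'H-[8,8'-bichromene]-4,4'-dione
Product: 11 5,5',6,6',7,7'-hexahydroxy-3,3'-bis(4-hydroxyphenyl)-4H,4'H-[8,8'-bichromene]-4,4'-dione
Conditions: BBr3 (20 equiv), CH2Cl2, −78 °C → rt, argon; then ice-water
Reagents that add atoms: none
Why: Lewis-acid ether cleavage with BBr3: each methoxy oxygen binds boron and bromide removes the methyl group by SN2, the chelated O5 ethers going first, and the anhydrous low-temperature conditions leave the pyranone rings closed, so the substitution pattern cannot isomerise by ring opening and reclosure.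

Compound list
1 | 2-bromo-3,4,5-trimethoxybenzaldehyde | O=Cc1cc(OC)c(OC)c(OC)c1Br | starting material
2 | 4,4',5,5',6,6'-hexamethoxybiphenyl-2,2'-dicarbaldehyde (racemic axis) | O=Cc1cc(OC)c(OC)c(OC)c1-c1c(C=O)cc(OC)c(OC)c1OC | intermediate
3 | 4,4',5,5',6,6'-hexamethoxybiphenyl-2,2'-diyl diformate (not isolated) | O=COc1cc(OC)c(OC)c(OC)c1-c1c(OC=O)cc(OC)c(OC)c1OC | intermediate
4 | 4,4',5,5',6,6'-hexamethoxybiphenyl-2,2'-diol | Oc1cc(OC)c(OC)c(OC)c1-c1c(O)cc(OC)c(OC)c1OC | intermediate
5 | 4-methoxyphenylacetic acid | COc1ccc(CC(=O)O)cc1 | starting material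
6 | 4,4',5,5',6,6'-hexamethoxybiphenyl-2,2'-diyl bis[(4-methoxyphenyl)acetate] | COc1ccc(CC(=O)Oc2cc(OC)c(OC)c(OC)c2-c2c(OC(=O)Cc3ccc(OC)cc3)cc(OC)c(OC)c2OC)cc1 | intermediate
7 | 1,1'-(2,2'-dihydroxy-4,4',5,5',6,6'-hexamethoxybiphenyl-3,3'-diyl)bis[2-(4-methoxyphenyl)ethanone] | COc1ccc(CC(=O)c2c(O)c(-c3c(O)c(C(=O)Cc4ccc(OC)cc4)c(OC)c(OC)c3OC)c(OC)c(OC)c2OC)cc1 | intermediate
8 | N,N-dimethylformamide dimethyl acetal | COC(OC)N(C)C | starting material
9 | 1,1'-(2,2'-dihydroxy-4,4',5,5',6,6'-hexamethoxybiphenyl-3,3'-diyl)bis[3-(dimethylamino)-2-(4-methoxyphenyl)prop-2-en-1-one] (not isolated; enamine double-bond geometry not assigned, either isomer closes) | COc1ccc(cc1)C(=CN(C)C)C(=O)c1c(O)c(-c2c(O)c(C(=O)C(=CN(C)C)c3ccc(OC)cc3)c(OC)c(OC)c2OC)c(OC)c(OC)c1OC | intermediate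
10 | 5,5',6,6',7,7'-hexamethoxy-3,3'-bis(4-methoxyphenyl)-4H,4'H-[8,8'-bichromene]-4,4'-dione | O=c1c(-c2ccc(OC)cc2)coc2c(-c3c(OC)c(OC)c(OC)c4c(=O)c(-c5ccc(OC)cc5)coc34)c(OC)c(OC)c(OC)c12 | intermediate
11 | 5,5',6,6',7,7'-hexahydroxy-3,3'-bis(4-hydroxyphenyl)-4H,4'H-[8,8'-bichromene]-4,4'-dione (CNP0254964.0, racemic axis) | O=c1c(-c2ccc(O)cc2)coc2c(-c3c(O)c(O)c(O)c4c(=O)c(-c5ccc(O)cc5)coc34)c(O)c(O)c(O)c12 | target

Total step count: 6
Longest linear sequence: 6 steps (1 → 2 → 4 → 6 → 7 → 10 → 11)

Steps most likely to fail

1. Step 4. The arylacetyl electrophile may lose CO and transfer a 4-methoxybenzyl group instead of the acyl group, or the Lewis acid may cleave the O5 methyl ether next to the new ketone, which would remove the distinction between O8a and O5 in the later closure. The fallback avoids the O-to-C shift and acylates carbon directly. It sets out from biphenol 4, which would undergo a twofold Hoesch reaction with 4-methoxyphenylacetonitrile (ZnCl2, dry HCl, Et2O, 0 °C). The nitrilium electrophile cannot lose CO and should attack the same C4a positions, giving the bis(ketiminium chloride) F1. Hydrolysis of F1 in warm water would return to the route at 7.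

2. Step 1. Hydrodebromination of 1 and stalling of the coupling at a carbon flanked by two ortho substituents may limit the formation of the tetra-ortho-substituted axis on copper. The fallback replaces the reductive homocoupling by a cross-coupling. It sets out from 1, which by Miyaura borylation (B2pin2, PdCl2(dppf), KOAc, dioxane, 90 °C) would give 3,4,5-trimethoxy-2-(4,4,5,5-tetramethyl-1,3,2-dioxaborolan-2-yl)benzaldehyde F2. Suzuki–Miyaura coupling of F2 with a second equivalent of 1 (Pd(OAc)2, SPhos, K3PO4, toluene/water, 100 °C) would return to the route at 2.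

3. Step 6. Ether cleavage may stop short within the crowded C5–C7 triads, the pyrogallol-type units may hold boron tightly, and these units may oxidise in air during isolation of the free octaphenol. The fallback changes both the cleavage mechanism and the way the product is isolated. It sets out from 10, which would be demethylated in a melt of pyridinium chloride (about 190 °C, argon), where the ether oxygen is protonated and chloride attacks the methyl group without boron. The crude polyphenol would be acetylated in the same flask (Ac2O, pyridine) and purified as the octaacetate of the target, 4,4'-dioxo-3,3'-bis(4-acetoxyphenyl)-4H,4'H-[8,8'-bichromene]-5,5',6,6',7,7'-hexayl hexaacetate F3. Acid-catalysed methanolysis of F3 (HCl cat., degassed MeOH, 50 °C) would return to the route at 11.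

Further compounds
F1 | step 4 | 1,1'-(2,2'-dihydroxy-4,4',5,5',6,6'-hexamethoxybiphenyl-3,3'-diyl)bis[2-(4-methoxyphenyl)ethan-1-iminium] dichloride | COc1ccc(CC(=[NH2+])c2c(O)c(-c3c(O)c(C(=[NH2+])Cc4ccc(OC)cc4)c(OC)c(OC)c3OC)c(OC)c(OC)c2OC)cc1.[Cl-].[Cl-]
F2 | step 1 | 3,4,5-trimethoxy-2-(4,4,5,5-tetramethyl-1,3,2-dioxaborolan-2-yl)benzaldehyde | O=Cc1cc(OC)c(OC)c(OC)c1B1OC(C)(C)C(C)(C)O1
F3 | step 6 | 4,4'-dioxo-3,3'-bis(4-acetoxyphenyl)-4H,4'H-[8,8'-bichromene]-5,5',6,6',7,7'-hexayl hexaacetate | O=c1c(-c2ccc(OC(C)=O)cc2)coc2c(-c3c(OC(C)=O)c(OC(C)=O)c(OC(C)=O)c4c(=O)c(-c5ccc(OC(C)=O)cc5)coc34)c(OC(C)=O)c(OC(C)=O)c(OC(C)=O)c12
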